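Ring C is viewed at the flavone oxidation level. There, the three-carbon bridge C4–C3–C2 between C4a and O1 of ring A, bearing ring B at C2, equals one molecule of CO (C4) plus the two sp carbons of an arylacetylene (C3, C2). One palladium-catalysed carbonylative coupling–cyclisation forges C4a–C4, C4–C3 and O1–C2 and closes ring C. Its precursors are a 2-iodophenol carrying the future 7-oxygen as a TIPS ether, CO, and 1-ethynyl-4-geranyloxybenzene with the geranyl ether already in place. The single stereocentre, C2 (S), follows by ligand-controlled copper hydride conjugate reduction, and buffered fluoride then frees the 7-hydroxyl.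

Key step: step 3

Assumption: the target SMILES reads as 2S. (S)-DTBM-SEGPHOS is assumed to deliver hydride to the face of C2 that gives 2S, by analogy with β-substituted cycloalkenones; if a trial run shows the opposite sense, the equally available (R)-ligand takes its place.
Assumption: 4-ethynylphenol is taken as a catalogue compound, stored cold and used promptly because it tends to polymerise.
Throughout, geranyl means (2E)-3,7-dimethylocta-2,6-dien-1-yl.

Step 1
Reactants: 1 4-iodoresorcinol (4-iodobenzene-1,3-diol)
Product: 2 2-iodo-5-(triisopropylsilyloxy)phenol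
Conditions: TIPSCl (1.0 equiv), imidazole (2.2 equiv), DMF, 0 °C
Reagents that add atoms: triisopropylsilyl chloride (TIPSCl), CC(C)[Si](Cl)(C(C)C)C(C)C
Why: Imidazole-promoted silyl ether formation with the bulky chlorosilane should take place at the hydroxyl para to iodine, which has only hydrogen in both ortho positions, because the other hydroxyl is shielded by the large neighbouring iodine and one equivalent of reagent limits double silylation.

Step 2
Reactants: 3 4-ethynylphenol; 4 geranyl bromide
Product: 5 1-ethynyl-4-geranyloxybenzene
Conditions: K2CO3 (1.5 equiv), DMF, 0 °C to rt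
Reagents that add atoms: none
Why: In this Williamson ether synthesis the phenoxide displaces the primary allylic bromide by SN2 at C1 of the geranyl unit, leaving the E alkene unchanged, the alkyne C–H is far too weakly acidic for K2CO3, and the allylic ether meets no palladium before the key step.

Step 3
Reactants: 2 2-iodo-5-(triisopropylsilyloxy)phenol; 5 1-ethynyl-4-geranyloxybenzene; 6 carbon monoxide
Product: 9 4'-geranyloxy-7-(triisopropylsilyloxy)flavone, via ortho-hydroxyaryl ynone 7 (not isolated), via diethylamino enone 8 (not isolated)
Conditions: PdCl2(PPh3)2 (5 mol %), CO (1 atm), Et2NH, DMF, 60 °C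
Reagents that add atoms: none
Why: Zerovalent palladium, generated in the flask from PdCl2(PPh3)2, inserts into the C–I bond of 2, CO migratory insertion gives an aroyl–palladium iodide, and amine-assisted transfer of the acetylide of 5 followed by reductive elimination creates C4a–C4 and C4–C3 in ynone 7. Et2NH then adds to the alkyne carbon remote from the carbonyl to give push–pull enaminone 8, whose ortho-hydroxyl attacks that same carbon and expels the amine (protonated by the diethylammonium iodide already formed), creating O1–C2. The closest known reaction type is the carbonylative Sonogashira coupling–cyclisation of 2-iodophenols, CO and terminal arylalkynes to flavones. Ring C closes in the 6-endo mode, formally 6-endo-dig on 7 but in practice a 6-endo-trig addition–elimination on 8, and no stereocentre is formed. Three selectivities are needed, namely CO insertion before alkyne transfer (otherwise a 2-arylbenzofuran), alkyne rather than amine capture of the aroyl–palladium species (otherwise the diethylamide) and 6-endo rather than 5-exo closure (otherwise the aurone); they are secured by the electron-rich aryl group of 2, which migrates readily to CO, by leaving out copper salts, by the acidic arylalkyne C–H, and by the enaminone, in which C2 is the only electrophilic carbon within reach of the phenol. The geranyl ether should survive because its trisubstituted alkene binds zerovalent palladium far less readily than the C–I bond reacts, and the moderate temperature keeps allylic ionisation and Claisen rearrangement out of reach.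

Step 4
Reactants: 9 4'-geranyloxy-7-(triisopropylsilyloxy)flavone
Product: 11 (2S)-4'-geranyloxy-7-(triisopropylsilyloxy)flavanone, via silyl enol ether 10 (not isolated)
Conditions: Cu(OAc)2 (5 mol %), (S)-DTBM-SEGPHOS (5.5 mol %), (EtO)2MeSiH (3 equiv), toluene, 0 °C to rt; then AcOH, THF–H2O, 0 °C
Reagents that add atoms: none
Why: This is a copper hydride catalysed asymmetric conjugate reduction (1,4-hydrosilylation), a reaction type known for chromones and β,β-disubstituted enones, in which the monovalent copper hydride formed from Cu(OAc)2 and the silane delivers hydride to C2 on the face left open by the C2-symmetric bisphosphine and so sets C2 as S, σ-bond metathesis with the silane traps the copper enolate as 10 (guarding C4 against 1,2-reduction and the C2–O1 bond against β-elimination), mild acid hydrolysis releases the ketone, and the unactivated geranyl alkenes are inert to copper hydride.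

Step 5
Reactants: 11 (2S)-4'-geranyloxy-7-(triisopropylsilyloxy)flavanone
Product: 12 (2S)-4'-geranyloxy-7-hydroxyflavanone (CNP0302343.1)
Conditions: TBAF (1.1 equiv), AcOH (1.5 equiv), THF, 0 °C
Reagents that add atoms: none
Why: In this fluoride-mediated desilylation the aryl silyl ether para to the C4 carbonyl is activated and should cleave quickly at 0 °C, while acetic acid protonates the phenoxide and keeps the medium too weakly basic for enolisation and retro-oxa-Michael opening to the chalcone, so C2 stays S and the acid-sensitive geranyl ether is untouched.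

Compound list
1 | 4-iodoresorcinol (4-iodobenzene-1,3-diol) | Oc1ccc(I)c(O)c1 | starting material
2 | 2-iodo-5-(triisopropylsilyloxy)phenol | Oc1cc(O[Si](C(C)C)(C(C)C)C(C)C)ccc1I | intermediate
3 | 4-ethynylphenol | C#Cc1ccc(O)cc1 | starting material
4 | geranyl bromide, (2E)-1-bromo-3,7-dimethylocta-2,6-diene | CC(C)=CCC/C(C)=C/CBr | starting material
5 | 1-ethynyl-4-geranyloxybenzene | CC(C)=CCC/C(C)=C/COc1ccc(C#C)cc1 | intermediate
6 | carbon monoxide | [C-]#[O+] | starting material
7 | 3-[4-(geranyloxy)phenyl]-1-[2-hydroxy-4-(triisopropylsilyloxy)phenyl]prop-2-yn-1-one | CC(C)=CCC/C(C)=C/COc1ccc(C#CC(=O)c2ccc(O[Si](C(C)C)(C(C)C)C(C)C)cc2O)cc1 | intermediate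
8 | (E)-3-(diethylamino)-3-[4-(geranyloxy)phenyl]-1-[2-hydroxy-4-(triisopropylsilyloxy)phenyl]prop-2-en-1-one | CC(C)=CCC/C(C)=C/COc1ccc(/C(=C\C(=O)c2ccc(O[Si](C(C)C)(C(C)C)C(C)C)cc2O)N(CC)CC)cc1 | intermediate
9 | 4'-geranyloxy-7-(triisopropylsilyloxy)flavone | CC(C)=CCC/C(C)=C/COc1ccc(-c2cc(=O)c3ccc(O[Si](C(C)C)(C(C)C)C(C)C)cc3o2)cc1 | intermediate
10 | (2S)-4-[diethoxy(methyl)silyloxy]-2-[4-(geranyloxy)phenyl]-7-(triisopropylsilyloxy)-2H-chromene | CC(C)=CCC/C(C)=C/COc1ccc([C@@H]2C=C(O[Si](C)(OCC)OCC)c3ccc(O[Si](C(C)C)(C(C)C)C(C)C)cc3O2)cc1 | intermediate
11 | (2S)-4'-geranyloxy-7-(triisopropylsilyloxy)flavanone | CC(C)=CCC/C(C)=C/COc1ccc([C@@H]2CC(=O)c3ccc(O[Si](C(C)C)(C(C)C)C(C)C)cc3O2)cc1 | intermediate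
12 | (2S)-4'-geranyloxy-7-hydroxyflavanone, (2S)-2-[4-(geranyloxy)phenyl]-7-hydroxy-2,3-dihydro-4H-chromen-4-one | CC(C)=CCC/C(C)=C/COc1ccc([C@@H]2CC(=O)c3ccc(O)cc3O2)cc1 | target

Total step count: 5. Longest linear sequence: 4 steps (1 to 2 to 9 to 11 to 12, or equally 3 to 5 to 9 to 11 to 12).

Steps most likely to fail

Step 4.
- **What may go wrong:** Facial discrimination may be weak, because the flat 2-aryl group offers the catalyst less steric contrast than a 2-alkyl group. Hydride transfer to the doubly donor-substituted C2 may be slow. The copper enolate may open by β-elimination of the aryloxide before it is silylated.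
- **Fallback:** It sets out from 9 and comes back at 11. The conjugate reduction is run without stereocontrol, using the more reactive achiral ligand 1,2-bis(diphenylphosphino)benzene (Cu(OAc)2, (EtO)2MeSiH, toluene). This should give the racemic silyl enol ether F1 and, after mild acid hydrolysis, racemic 4'-geranyloxy-7-(triisopropylsilyloxy)flavanone F2. The racemate is then resolved kinetically by Noyori-type asymmetric transfer hydrogenation (Cp*RhCl[(R,R)-TsDPEN], HCO2H–Et3N, EtOAc, rt, stopped near half conversion), a known way to enantiopure flavanones. The R ketone should be reduced faster, to the cis-(2R,4R)-flavan-4-ol F3. The unreacted S ketone, separated by chromatography, is 11.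

Step 3.
- **What may go wrong:** Zerovalent palladium may ionise the geranyl aryl ether, with Et2NH acting as allyl acceptor. The amine may capture the aroyl–palladium species. Coupling may occur without CO uptake, followed by benzofuran closure. The reaction may stall at the enaminone stage, or the silyl ether may be lost slowly in the warm amine.
- **Fallback:** It is free of palladium, sets out from 5 and comes back at 7. Purchased 2,4-dihydroxybenzaldehyde F4 is silylated with TIPSCl and imidazole at the 4-hydroxyl, since the 2-hydroxyl is held in a hydrogen bond to the aldehyde, to give 2-hydroxy-4-(triisopropylsilyloxy)benzaldehyde F5. Alkyne 5 is deprotonated with n-BuLi (THF, −78 °C) to the lithium acetylide F6. Two equivalents of it are used, one being consumed by the phenol and returned as 5. Addition to F5 and an acetic acid quench give the racemic propargylic alcohol F7. MnO2 in CH2Cl2 oxidises this benzylic–propargylic alcohol to ynone 7, now isolated. Et2NH in EtOH then carries 7 through 8 to 9.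

Step 1.
- **What may go wrong:** Discrimination between the two hydroxyls may be incomplete, because the hindered one is also the more acidic. This would give regioisomeric and doubly silylated material that is laborious to separate.
- **Fallback:** It sets out from 1 and comes back at 9, and it removes the need for any differentiation. Both hydroxyls are acetylated (Ac2O, pyridine) to 4-iodo-1,3-phenylene diacetate F8. The known carbonylative annulation of iodophenol acetates is then run with 5 and 6 under the palladium, CO and Et2NH regime of step 3 with extra amine. The amine also strips both acetates, which should give 4'-geranyloxy-7-hydroxyflavone F9. Its only hydroxyl is silylated with TIPSCl and imidazole to 9.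

Further compounds
F1 | step 4 | racemic 4-[diethoxy(methyl)silyloxy]-2-[4-(geranyloxy)phenyl]-7-(triisopropylsilyloxy)-2H-chromene | CC(C)=CCC/C(C)=C/COc1ccc(C2C=C(O[Si](C)(OCC)OCC)c3ccc(O[Si](C(C)C)(C(C)C)C(C)C)cc3O2)cc1
F2 | step 4 | racemic 4'-geranyloxy-7-(triisopropylsilyloxy)flavanone | CC(C)=CCC/C(C)=C/COc1ccc(C2CC(=O)c3ccc(O[Si](C(C)C)(C(C)C)C(C)C)cc3O2)cc1
F3 | step 4 | cis-(2R,4R)-4'-geranyloxy-7-(triisopropylsilyloxy)flavan-4-ol | CC(C)=CCC/C(C)=C/COc1ccc([C@H]2C[C@@H](O)c3ccc(O[Si](C(C)C)(C(C)C)C(C)C)cc3O2)cc1
F4 | step 3 | 2,4-dihydroxybenzaldehyde (purchased) | O=Cc1ccc(O)cc1O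
F5 | step 3 | 2-hydroxy-4-(triisopropylsilyloxy)benzaldehyde | O=Cc1ccc(O[Si](C(C)C)(C(C)C)C(C)C)cc1O
F6 | step 3 | lithium acetylide of 5 | CC(C)=CCC/C(C)=C/COc1ccc(C#C[Li])cc1
F7 | step 3 | racemic 3-[4-(geranyloxy)phenyl]-1-[2-hydroxy-4-(triisopropylsilyloxy)phenyl]prop-2-yn-1-ol | CC(C)=CCC/C(C)=C/COc1ccc(C#CC(O)c2ccc(O[Si](C(C)C)(C(C)C)C(C)C)cc2O)cc1
F8 | step 1 | 4-iodo-1,3-phenylene diacetate | CC(=O)Oc1ccc(I)c(OC(C)=O)c1
F9 | step 1 | 4'-geranyloxy-7-hydroxyflavone | CC(C)=CCC/C(C)=C/COc1ccc(-c2cc(=O)c3ccc(O)cc3o2)cc1
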